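Both rings C are cut at C2–C3 and C2''–C3'', each a bond between a former acetyl methyl carbon and an aroyl carbon; in rings A and A'' that acetyl sits ortho to the oxygen that becomes O1 or O1''. The key step therefore treats diester 17 with base once: the 4-methoxybenzoate on the ring A oxygen flanked by acetyl and the C8 diaryl ether oxygen, and the benzoate that links the ether's second ring to ring A'', both migrate from oxygen to carbon and give bis(2-hydroxyaryl) 1,3-diketone 18. Acid then closes both pyranones and hydrogenolysis removes four benzyl groups.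

Key step: step 13

Remark: the target has no stereocentre; the carbinol carbon of 10 is formed racemic and is erased by the oxidation in step 8. Benzyl bromide and allyl bromide are taken as commercial reagents.

Step 1
Reactants: 1 2,4,6-trihydroxybenzaldehyde
Product: 2 2,4-bis(benzyloxy)-6-hydroxybenzaldehyde
Conditions: BnBr (2.1 equiv), K2CO3, DMF, 0 °C to rt
Reagents that add atoms: benzyl bromide, BrCc1ccccc1
Why: Williamson etherification in which the 4-OH and one ortho OH are alkylated while the remaining ortho OH, hydrogen-bonded to the formyl oxygen, should stay free at two equivalents of halide.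

Step 2
Reactants: 2 2,4-bis(benzyloxy)-6-hydroxybenzaldehyde
Product: 3 2-(allyloxy)-4,6-bis(benzyloxy)benzaldehyde
Conditions: allyl bromide (1.5 equiv), K2CO3, DMF, 60 °C
Reagents that add atoms: allyl bromide, C=CCBr
Why: Williamson etherification of the chelated phenol on warming, with allyl chosen because an alkyl group cannot migrate to a neighbouring phenoxide and is later removed under neutral palladium catalysis in the presence of benzyl ethers.

Step 3
Reactants: 3 2-(allyloxy)-4,6-bis(benzyloxy)benzaldehyde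
Product: 5 2-(allyloxy)-4,6-bis(benzyloxy)phenol, via aryl formate 4 (not isolated)
Conditions: mCPBA (1.1 equiv), CH2Cl2, 0 °C to rt; aq. NaHCO3 wash; then K2CO3 (cat.), MeOH, rt, N2
Reagents that add atoms: mCPBA, OOC(=O)c1cccc(Cl)c1
Why: Baeyer–Villiger (Dakin-type) oxidation in which the trialkoxyaryl group migrates in the peracid adduct far faster than hydride and faster than the terminal alkene is epoxidised, followed by mild methanolysis of the formate to the phenol.

Step 4
Reactants: 5 2-(allyloxy)-4,6-bis(benzyloxy)phenol; 6 tert-butyl 4-fluorobenzoate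
Product: 7 tert-butyl 4-[2-(allyloxy)-4,6-bis(benzyloxy)phenoxy]benzoate
Conditions: Cs2CO3 (2 equiv), degassed DMSO, 110 °C, N2
Reagents that add atoms: none
Why: Nucleophilic aromatic substitution (SNAr) in which the electron-rich caesium phenoxide adds para to the ester carbonyl and fluoride leaves, the tert-butyl ester resisting transesterification and the arylated oxygen being fixed as the one that came from the formyl carbon.

Step 5
Reactants: 7 tert-butyl 4-[2-(allyloxy)-4,6-bis(benzyloxy)phenoxy]benzoate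
Product: 8 tert-butyl 4-[2,4-bis(benzyloxy)-6-hydroxyphenoxy]benzoate
Conditions: Pd(PPh3)4 (5 mol %), morpholine, THF, rt
Reagents that add atoms: none
Why: Tsuji–Trost deallylation in which zerovalent palladium ionises the allyl aryl ether to a π-allyl complex that morpholine intercepts, leaving benzyl ethers and the tert-butyl ester untouched.

Step 6
Reactants: 8 tert-butyl 4-[2,4-bis(benzyloxy)-6-hydroxyphenoxy]benzoate
Product: 9 tert-butyl 4-[4,6-bis(benzyloxy)-3-formyl-2-hydroxyphenoxy]benzoate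
Conditions: MgCl2 (2 equiv), Et3N (4 equiv), (CH2O)n (7 equiv), MeCN, reflux
Reagents that add atoms: paraformaldehyde (as formaldehyde), C=O
Why: Magnesium-mediated ortho-formylation of a phenol (Casnati–Skattebøl), which delivers formaldehyde only to a carbon ortho to the OH, here the single free one between the OH and a benzyloxy group, so the competing position between the two benzyloxy groups is excluded; a second formaldehyde takes up hydride and leaves as methanol.

Step 7
Reactants: 9 tert-butyl 4-[4,6-bis(benzyloxy)-3-formyl-2-hydroxyphenoxy]benzoate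
Product: 10 tert-butyl 4-[4,6-bis(benzyloxy)-2-hydroxy-3-(1-hydroxyethyl)phenoxy]benzoate (racemic)
Conditions: MeMgBr (3 equiv), THF, −78 to −20 °C; sat. aq. NH4Cl
Reagents that add atoms: methylmagnesium bromide, C[Mg]Br
Why: Grignard 1,2-addition to the aldehyde at low temperature, where the hindered tert-butyl ester should not react and one equivalent is spent on the phenol; the carbinol centre forms without control (racemic) and is removed in the next step.

Step 8
Reactants: 10 tert-butyl 4-[4,6-bis(benzyloxy)-2-hydroxy-3-(1-hydroxyethyl)phenoxy]benzoate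
Product: 11 tert-butyl 4-[3-acetyl-4,6-bis(benzyloxy)-2-hydroxyphenoxy]benzoate
Conditions: activated MnO2 (excess), CH2Cl2, rt
Reagents that add atoms: none
Why: MnO2 oxidation of an electron-rich benzylic alcohol to the hydrogen-bonded ortho-hydroxyacetophenone, a mild heterogeneous oxidation that leaves the phenol, benzyl ethers and ester alone.

Step 9
Reactants: 11 tert-butyl 4-[3-acetyl-4,6-bis(benzyloxy)-2-hydroxyphenoxy]benzoate; 12 4-methoxybenzoyl chloride
Product: 13 tert-butyl 4-{3-acetyl-4,6-bis(benzyloxy)-2-[(4-methoxybenzoyl)oxy]phenoxy}benzoate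
Conditions: Et3N (2 equiv), DMAP (0.2 equiv), CH2Cl2, 0 °C to rt
Reagents that add atoms: none
Why: DMAP-catalysed O-acylation of the only free, chelated phenol with the acid chloride, under amine base too weak to enolise the methyl ketone and start acyl migration.

Step 10
Reactants: 13 tert-butyl 4-{3-acetyl-4,6-bis(benzyloxy)-2-[(4-methoxybenzoyl)oxy]phenoxy}benzoate
Product: 14 4-{3-acetyl-4,6-bis(benzyloxy)-2-[(4-methoxybenzoyl)oxy]phenoxy}benzoic acid
Conditions: TFA/CH2Cl2 (1:4), 0 °C to rt
Reagents that add atoms: none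
Why: Acidolysis of the tert-butyl ester through the tert-butyl cation with loss of isobutene, conditions under which the aryl ester, methyl ketone and the benzyl ethers of the now acyl-deactivated ring should survive.

Step 11
Reactants: 15 2',4',6'-trihydroxyacetophenone
Product: 16 1-[2,4-bis(benzyloxy)-6-hydroxyphenyl]ethanone
Conditions: BnBr (2.1 equiv), K2CO3, DMF, rt
Reagents that add atoms: benzyl bromide, BrCc1ccccc1
Why: Williamson etherification that stops at the dibenzyl ether because the last ortho OH is chelated to the acetyl carbonyl.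

Step 12
Reactants: 14 4-{3-acetyl-4,6-bis(benzyloxy)-2-[(4-methoxybenzoyl)oxy]phenoxy}benzoic acid; 16 1-[2,4-bis(benzyloxy)-6-hydroxyphenyl]ethanone
Product: 17 2-acetyl-3,5-bis(benzyloxy)phenyl 4-{3-acetyl-4,6-bis(benzyloxy)-2-[(4-methoxybenzoyl)oxy]phenoxy}benzoate
Conditions: DCC (1.2 equiv), DMAP (0.15 equiv), CH2Cl2, 0 °C to rt
Reagents that add atoms: none
Why: Steglich esterification, in which carbodiimide activation of the acid and DMAP acyl transfer should esterify the chelated phenol at room temperature without disturbing the existing aryl ester.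

Step 13
Reactants: 17 2-acetyl-3,5-bis(benzyloxy)phenyl 4-{3-acetyl-4,6-bis(benzyloxy)-2-[(4-methoxybenzoyl)oxy]phenoxy}benzoate
Product: 18 1-[4,6-bis(benzyloxy)-3-(4-{3-[2,4-bis(benzyloxy)-6-hydroxyphenyl]-3-oxopropanoyl}phenoxy)-2-hydroxyphenyl]-3-(4-methoxyphenyl)propane-1,3-dione
Conditions: LiN(SiMe3)2 (5.5 equiv), THF, −78 to 0 °C; 1 M HCl quench
Reagents that add atoms: none
Why: The amide base deprotonates both acetyl groups, and on warming each enolate carbon adds to the ester carbonyl on the oxygen ortho to it through a six-membered cyclic tetrahedral adduct that collapses to the aryloxide of a 1,3-diketone, so C2–C3 and C2''–C3'' form by two O-to-C acyl shifts (Baker–Venkataraman rearrangement, well known for 2-aroyloxyacetophenones and here run twice in one molecule). No ring is closed and no stereocentre is created. The selectivity needed is the pairing of each acyl group with its own methyl ketone, and it is secured because only the ortho ester is within reach of a six-membered transition state, attack on the remote ester requiring a macrocyclic one, so the 4-methoxybenzoyl group stays on ring A and the aryloxybenzoyl group on ring A''. A non-nucleophilic base in more than four equivalents (each rearranged unit ends as a dianion) should avoid ester cleavage and drive both transfers to completion. Since the only ester on ring A sits on the oxygen between the acetyl carbon and the diaryl ether carbon, the phenol set free there is the future O1 next to C8.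

Step 14
Reactants: 18 1-[4,6-bis(benzyloxy)-3-(4-{3-[2,4-bis(benzyloxy)-6-hydroxyphenyl]-3-oxopropanoyl}phenoxy)-2-hydroxyphenyl]-3-(4-methoxyphenyl)propane-1,3-dione
Product: 19 5,7-bis(benzyloxy)-8-{4-[5,7-bis(benzyloxy)-4-oxo-4H-chromen-2-yl]phenoxy}-2-(4-methoxyphenyl)-4H-chromen-4-one
Conditions: TsOH·H2O (0.2 equiv), toluene, 90 °C
Reagents that add atoms: none
Why: Acid-catalysed cyclodehydration of both 2-hydroxyaryl 1,3-diketones, each free phenol adding to the enolised aroyl carbonyl with loss of water, and since the other ortho oxygen of each ring is benzylated only the 8-aryloxy isomer can form.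

Step 15
Reactants: 19 5,7-bis(benzyloxy)-8-{4-[5,7-bis(benzyloxy)-4-oxo-4H-chromen-2-yl]phenoxy}-2-(4-methoxyphenyl)-4H-chromen-4-one
Product: 20 5,7-dihydroxy-8-[4-(5,7-dihydroxy-4-oxo-4H-chromen-2-yl)phenoxy]-2-(4-methoxyphenyl)-4H-chromen-4-one
Conditions: H2 (1 atm), 10% Pd/C, THF/MeOH (1:1), rt
Reagents that add atoms: none
Why: Catalytic hydrogenolysis of the four benzyl aryl ethers, under which the aryl methyl ether, the diaryl ether and the pyranone double bonds should be inert at ambient pressure and temperature.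

Compound list
1 | 2,4,6-trihydroxybenzaldehyde | O=Cc1c(O)cc(O)cc1O | starting material
2 | 2,4-bis(benzyloxy)-6-hydroxybenzaldehyde | O=Cc1c(O)cc(OCc2ccccc2)cc1OCc1ccccc1 | intermediate
3 | 2-(allyloxy)-4,6-bis(benzyloxy)benzaldehyde | C=CCOc1cc(OCc2ccccc2)cc(OCc2ccccc2)c1C=O | intermediate
4 | 2-(allyloxy)-4,6-bis(benzyloxy)phenyl formate | C=CCOc1cc(OCc2ccccc2)cc(OCc2ccccc2)c1OC=O | intermediate
5 | 2-(allyloxy)-4,6-bis(benzyloxy)phenol | C=CCOc1cc(OCc2ccccc2)cc(OCc2ccccc2)c1O | intermediate
6 | tert-butyl 4-fluorobenzoate | CC(C)(C)OC(=O)c1ccc(F)cc1 | starting material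
7 | tert-butyl 4-[2-(allyloxy)-4,6-bis(benzyloxy)phenoxy]benzoate | C=CCOc1cc(OCc2ccccc2)cc(OCc2ccccc2)c1Oc1ccc(cc1)C(=O)OC(C)(C)C | intermediate
8 | tert-butyl 4-[2,4-bis(benzyloxy)-6-hydroxyphenoxy]benzoate | Oc1cc(OCc2ccccc2)cc(OCc2ccccc2)c1Oc1ccc(cc1)C(=O)OC(C)(C)C | intermediate
9 | tert-butyl 4-[4,6-bis(benzyloxy)-3-formyl-2-hydroxyphenoxy]benzoate | O=Cc1c(O)c(Oc2ccc(cc2)C(=O)OC(C)(C)C)c(OCc2ccccc2)cc1OCc1ccccc1 | intermediate
10 | tert-butyl 4-[4,6-bis(benzyloxy)-2-hydroxy-3-(1-hydroxyethyl)phenoxy]benzoate (racemic) | CC(O)c1c(O)c(Oc2ccc(cc2)C(=O)OC(C)(C)C)c(OCc2ccccc2)cc1OCc1ccccc1 | intermediate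
11 | tert-butyl 4-[3-acetyl-4,6-bis(benzyloxy)-2-hydroxyphenoxy]benzoate | CC(=O)c1c(O)c(Oc2ccc(cc2)C(=O)OC(C)(C)C)c(OCc2ccccc2)cc1OCc1ccccc1 | intermediate
12 | 4-methoxybenzoyl chloride | COc1ccc(cc1)C(Cl)=O | starting material
13 | tert-butyl 4-{3-acetyl-4,6-bis(benzyloxy)-2-[(4-methoxybenzoyl)oxy]phenoxy}benzoate | COc1ccc(cc1)C(=O)Oc1c(Oc2ccc(cc2)C(=O)OC(C)(C)C)c(OCc2ccccc2)cc(OCc2ccccc2)c1C(C)=O | intermediate
14 | 4-{3-acetyl-4,6-bis(benzyloxy)-2-[(4-methoxybenzoyl)oxy]phenoxy}benzoic acid | COc1ccc(cc1)C(=O)Oc1c(Oc2ccc(cc2)C(O)=O)c(OCc2ccccc2)cc(OCc2ccccc2)c1C(C)=O | intermediate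
15 | 2',4',6'-trihydroxyacetophenone | CC(=O)c1c(O)cc(O)cc1O | starting material
16 | 1-[2,4-bis(benzyloxy)-6-hydroxyphenyl]ethanone | CC(=O)c1c(O)cc(OCc2ccccc2)cc1OCc1ccccc1 | intermediate
17 | 2-acetyl-3,5-bis(benzyloxy)phenyl 4-{3-acetyl-4,6-bis(benzyloxy)-2-[(4-methoxybenzoyl)oxy]phenoxy}benzoate | COc1ccc(cc1)C(=O)Oc1c(Oc2ccc(cc2)C(=O)Oc2cc(OCc3ccccc3)cc(OCc3ccccc3)c2C(C)=O)c(OCc2ccccc2)cc(OCc2ccccc2)c1C(C)=O | intermediate
18 | 1-[4,6-bis(benzyloxy)-3-(4-{3-[2,4-bis(benzyloxy)-6-hydroxyphenyl]-3-oxopropanoyl}phenoxy)-2-hydroxyphenyl]-3-(4-methoxyphenyl)propane-1,3-dione | COc1ccc(cc1)C(=O)CC(=O)c1c(O)c(Oc2ccc(cc2)C(=O)CC(=O)c2c(O)cc(OCc3ccccc3)cc2OCc2ccccc2)c(OCc2ccccc2)cc1OCc1ccccc1 | intermediate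
19 | 5,7-bis(benzyloxy)-8-{4-[5,7-bis(benzyloxy)-4-oxo-4H-chromen-2-yl]phenoxy}-2-(4-methoxyphenyl)-4H-chromen-4-one | COc1ccc(cc1)-c1cc(=O)c2c(OCc3ccccc3)cc(OCc3ccccc3)c(Oc3ccc(cc3)-c3cc(=O)c4c(OCc5ccccc5)cc(OCc5ccccc5)cc4o3)c2o1 | intermediate
20 | 5,7-dihydroxy-8-[4-(5,7-dihydroxy-4-oxo-4H-chromen-2-yl)phenoxy]-2-(4-methoxyphenyl)-4H-chromen-4-one | COc1ccc(-c2cc(=O)c3c(O)cc(O)c(Oc4ccc(-c5cc(=O)c6c(O)cc(O)cc6o5)cc4)c3o2)cc1 | target

Total step count: 15. Longest linear sequence: 14 steps (steps 1–10, then 12–15); step 11 is a one-step side branch.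

Steps most likely to fail

Step 13. The second acyl transfer may stall, or an acyl group may be lost by intermolecular transacylation, so that mono-rearranged and de-acylated material accumulates. The fallback runs the two acyl transfers one after the other and sets out from 13:
- LiN(SiMe3)2 (3 equiv) in THF, −78 to 0 °C, should rearrange the single aryl ester of 13 to tert-butyl 4-{4,6-bis(benzyloxy)-2-hydroxy-3-[3-(4-methoxyphenyl)-3-oxopropanoyl]phenoxy}benzoate F1.
- TFA in CH2Cl2, rt to 40 °C, should close the first pyranone and cleave the tert-butyl ester, giving 4-{[5,7-bis(benzyloxy)-2-(4-methoxyphenyl)-4-oxo-4H-chromen-8-yl]oxy}benzoic acid F2.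
- DCC/DMAP coupling with 16 should give 2-acetyl-3,5-bis(benzyloxy)phenyl 4-{[5,7-bis(benzyloxy)-2-(4-methoxyphenyl)-4-oxo-4H-chromen-8-yl]oxy}benzoate F3.
- A second single Baker–Venkataraman rearrangement with LiN(SiMe3)2 should give 1-[2,4-bis(benzyloxy)-6-hydroxyphenyl]-3-(4-{[5,7-bis(benzyloxy)-2-(4-methoxyphenyl)-4-oxo-4H-chromen-8-yl]oxy}phenyl)propane-1,3-dione F4.
- TsOH·H2O in toluene at 90 °C closes the second pyranone, and the route is rejoined at 19.

Step 4. Substitution at the weakly activated fluoroarene by a di-ortho-substituted phenoxide may be slow, and the electron-rich phenoxide may oxidise on prolonged heating. The fallback forms the ether at the aldehyde oxidation level with a much stronger SNAr acceptor and sets out from 5: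
- 4-Fluorobenzaldehyde, K2CO3, DMF, 90 °C under N2 should give 4-[2-(allyloxy)-4,6-bis(benzyloxy)phenoxy]benzaldehyde F5.
- Pinnick oxidation (NaClO2, NaH2PO4, 2-methyl-2-butene, tBuOH/H2O) should give 4-[2-(allyloxy)-4,6-bis(benzyloxy)phenoxy]benzoic acid F6.
- tert-Butyl esterification (Boc2O, DMAP, tBuOH, 40 °C) rejoins the route at 7.

Step 1. The degree of O-alkylation may be poorly controlled, giving mono-, di- and tribenzyl ethers together with some C-benzylation. The fallback replaces partial alkylation by exhaustive alkylation and directed cleavage and sets out from 1: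
- BnBr (3.5 equiv), K2CO3, DMF, 60 °C should give 2,4,6-tris(benzyloxy)benzaldehyde F7.
- MgBr2·OEt2 in toluene/Et2O at reflux should remove one benzyl group ortho to the formyl group by chelation-controlled cleavage, rejoining the route at 2.

Further compounds
F1 | step 13 | tert-butyl 4-{4,6-bis(benzyloxy)-2-hydroxy-3-[3-(4-methoxyphenyl)-3-oxopropanoyl]phenoxy}benzoate | COc1ccc(cc1)C(=O)CC(=O)c1c(O)c(Oc2ccc(cc2)C(=O)OC(C)(C)C)c(OCc2ccccc2)cc1OCc1ccccc1
F2 | step 13 | 4-{[5,7-bis(benzyloxy)-2-(4-methoxyphenyl)-4-oxo-4H-chromen-8-yl]oxy}benzoic acid | COc1ccc(cc1)-c1cc(=O)c2c(OCc3ccccc3)cc(OCc3ccccc3)c(Oc3ccc(cc3)C(O)=O)c2o1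
F3 | step 13 | 2-acetyl-3,5-bis(benzyloxy)phenyl 4-{[5,7-bis(benzyloxy)-2-(4-methoxyphenyl)-4-oxo-4H-chromen-8-yl]oxy}benzoate | COc1ccc(cc1)-c1cc(=O)c2c(OCc3ccccc3)cc(OCc3ccccc3)c(Oc3ccc(cc3)C(=O)Oc3cc(OCc4ccccc4)cc(OCc4ccccc4)c3C(C)=O)c2o1
F4 | step 13 | 1-[2,4-bis(benzyloxy)-6-hydroxyphenyl]-3-(4-{[5,7-bis(benzyloxy)-2-(4-methoxyphenyl)-4-oxo-4H-chromen-8-yl]oxy}phenyl)propane-1,3-dione | COc1ccc(cc1)-c1cc(=O)c2c(OCc3ccccc3)cc(OCc3ccccc3)c(Oc3ccc(cc3)C(=O)CC(=O)c3c(O)cc(OCc4ccccc4)cc3OCc3ccccc3)c2o1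
F5 | step 4 | 4-[2-(allyloxy)-4,6-bis(benzyloxy)phenoxy]benzaldehyde | C=CCOc1cc(OCc2ccccc2)cc(OCc2ccccc2)c1Oc1ccc(C=O)cc1
F6 | step 4 | 4-[2-(allyloxy)-4,6-bis(benzyloxy)phenoxy]benzoic acid | C=CCOc1cc(OCc2ccccc2)cc(OCc2ccccc2)c1Oc1ccc(cc1)C(O)=O
F7 | step 1 | 2,4,6-tris(benzyloxy)benzaldehyde | O=Cc1c(OCc2ccccc2)cc(OCc2ccccc2)cc1OCc1ccccc1
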